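## Retrosynthetic overview

1. Target ⇒ bis-silyl ether ⇒ C7=C8 by aldol addition and β-elimination between a 2-bromo-4-silyloxy-4-octadienylcyclopentenone and a C1–C7 (4R)-silyloxy enal.
2. Enal ⇒ (R)-5-(hydroxymethyl)dihydrofuran-2(3H)-one (D-glutamic acid series, supplies C4) by lactone opening, then Swern oxidation and Wittig homologation.
3. Bromoenone ⇒ 4-hydroxy-4-octadienylcyclopent-2-enone by nucleophilic epoxidation, bromide opening and elimination, so the skipped diene never meets Br2.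
4. The only ring ⇒ Piancatelli rearrangement (4π conrotatory electrocyclization of a hydroxypentadienyl cation) of a 5-octadienylfurfuryl alcohol. C12 is created there as a racemate, and the 12R series is selected as a diastereomer after union with the enantiopure enal.
5. Furan ⇒ furfuryl alcohol + (2Z,5Z)-1-bromoocta-2,5-diene (from 1-bromopent-2-yne and propargyl alcohol, then cis-semihydrogenation). One ring only, formed in step 6.

Assumption: prostanoid locants are used in the comments (C1 = ester carbon, C8–C12 = ring, C13–C20 = octadienyl chain); 1, 2, 6, 17 and all unnumbered reagents are commercial.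

## Route

Step 1
Reactants: 1 1-bromopent-2-yne; 2 prop-2-yn-1-ol
Product: 3 octa-2,5-diyn-1-ol
Conditions: CuI (10 mol %), Cs2CO3, DMF, 23 °C
Reagents that add atoms: none
Why: Copper-catalysed propargylic substitution, in which the acetylide of 2 on monovalent copper displaces bromide from 1 in an SN2 sense to give the skipped diyne without allene formation; no stereocentre is involved.

Step 2
Reactants: 3 octa-2,5-diyn-1-ol
Product: 4 (2Z,5Z)-octa-2,5-dien-1-ol
Conditions: H2 (1 atm), Pd/CaCO3 poisoned with Pb(OAc)2, quinoline, EtOAc, 23 °C, stopped after 2 equiv H2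
Reagents that add atoms: none
Why: Lindlar semi-hydrogenation adds H2 syn to each alkyne on the metal surface, which sets both Z double bonds, and quinoline suppresses over-reduction.

Step 3
Reactants: 4 (2Z,5Z)-octa-2,5-dien-1-ol
Product: 5 (2Z,5Z)-1-bromoocta-2,5-diene
Conditions: CBr4, PPh3, CH2Cl2, 0 °C
Reagents that add atoms: tetrabromomethane (BrC(Br)(Br)Br)
Why: Appel bromination displaces the activated primary allylic oxygen by SN2 under neutral conditions, so both Z double bonds are kept.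

Step 4
Reactants: 6 furan-2-ylmethanol (furfuryl alcohol)
Product: 7 2-(furan-2-ylmethoxy)tetrahydro-2H-pyran
Conditions: 3,4-dihydro-2H-pyran, PPTS (cat.), CH2Cl2, 23 °C
Reagents that add atoms: 3,4-dihydro-2H-pyran (C1CCOC=C1)
Why: Acid-catalysed acetal formation masks the hydroxyl for the lithiation; the new acetal centre is racemic and is removed in step 6.

Step 5
Reactants: 7 2-(furan-2-ylmethoxy)tetrahydro-2H-pyran; 5 (2Z,5Z)-1-bromoocta-2,5-diene
Product: 9 2-({5-[(2Z,5Z)-octa-2,5-dien-1-yl]furan-2-yl}methoxy)tetrahydro-2H-pyran, via 5-lithiofuran 8 (not isolated)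
Conditions: n-BuLi, THF, −78 → 0 °C; then 5 (slight excess), −78 → 0 °C
Reagents that add atoms: none
Why: α-Lithiation of the furan at its only free α-position followed by SN2 alkylation with the primary allylic bromide joins ring and ω-chain at low temperature without touching the Z,Z-diene.

Step 6
Reactants: 9 2-({5-[(2Z,5Z)-octa-2,5-dien-1-yl]furan-2-yl}methoxy)tetrahydro-2H-pyran
Product: 11 rac-4-hydroxy-4-[(2Z,5Z)-octa-2,5-dien-1-yl]cyclopent-2-en-1-one, via free furfuryl alcohol 10 (not isolated)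
Conditions: ZnCl2, 1,4-dioxane/H2O (pH about 5, 0.02 M), 95 °C, Ar
Reagents that add atoms: water (O)
Why: Piancatelli rearrangement: after acetal hydrolysis the furfuryl cation takes up water at C5, the ring opens to a hydroxypentadienyl cation and 4π conrotatory electrocyclization closes the cyclopentenone, creating the tertiary carbinol C12 from a planar achiral cation, hence as a racemate that is carried on until step 13.

Step 7
Reactants: 11 rac-4-hydroxy-4-[(2Z,5Z)-octa-2,5-dien-1-yl]cyclopent-2-en-1-one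
Product: 12 4-hydroxy-4-[(2Z,5Z)-octa-2,5-dien-1-yl]-6-oxabicyclo[3.1.0]hexan-2-one (racemic, epoxide configuration not assigned)
Conditions: 30% aq. H2O2, NaOH (0.2 equiv), MeOH, −10 °C
Reagents that add atoms: hydrogen peroxide (OO)
Why: Weitz–Scheffer nucleophilic epoxidation attacks only the electron-poor enone double bond and leaves the skipped diene alone; the two epoxide stereocentres are erased in step 8.

Step 8
Reactants: 12 4-hydroxy-4-[(2Z,5Z)-octa-2,5-dien-1-yl]-6-oxabicyclo[3.1.0]hexan-2-one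
Product: 15 rac-2-bromo-4-hydroxy-4-[(2Z,5Z)-octa-2,5-dien-1-yl]cyclopent-2-en-1-one, via bromohydrin 13 (not isolated), via bromohydrin mesylate 14 (not isolated)
Conditions: LiBr, AcOH, THF, 23 °C; then crude, MsCl, Et3N, CH2Cl2, 0 °C
Reagents that add atoms: lithium bromide ([Li+].[Br-])
Why: Bromide opens the epoxy ketone by SN2 at the α-carbon, then only the secondary C11 hydroxyl is mesylated and lost by E1cB towards the acidic C10–H, which gives the 2-bromoenone and spares the tertiary C12 hydroxyl.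

Step 9
Reactants: 15 rac-2-bromo-4-hydroxy-4-[(2Z,5Z)-octa-2,5-dien-1-yl]cyclopent-2-en-1-one
Product: 16 rac-2-bromo-4-[(2Z,5Z)-octa-2,5-dien-1-yl]-4-[(triethylsilyl)oxy]cyclopent-2-en-1-one
Conditions: TESOTf, 2,6-lutidine, CH2Cl2, −78 → 0 °C
Reagents that add atoms: triethylsilyl trifluoromethanesulfonate (CC[Si](CC)(CC)OS(=O)(=O)C(F)(F)F)
Why: Silyl triflate silylation of the hindered tertiary alcohol removes the acidic proton and the retro-aldol pathway before enolate formation.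

Step 10
Reactants: 17 (R)-5-(hydroxymethyl)dihydrofuran-2(3H)-one
Product: 20 methyl (R)-4,5-bis[(triethylsilyl)oxy]pentanoate, via potassium carboxylate 18 (not isolated), via dihydroxy ester 19 (not isolated)
Conditions: KOH, MeOH/H2O, 23 °C; evaporate; MeI, DMF, 23 °C; then imidazole, TESCl, 0 → 23 °C
Reagents that add atoms: potassium hydroxide ([K+].[OH-]); iodomethane (CI); chlorotriethylsilane (CC[Si](Cl)(CC)CC)
Why: Lactone saponification, carboxylate O-methylation and silylation of both hydroxyls trap the open chain before it relactonises; no bond to the purchased C4 stereocentre is broken, so it stays R.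

Step 11
Reactants: 20 methyl (R)-4,5-bis[(triethylsilyl)oxy]pentanoate
Product: 22 methyl (4R,5E)-7-oxo-4-[(triethylsilyl)oxy]hept-5-enoate, via aldehyde 21 (not isolated)
Conditions: (COCl)2, DMSO, CH2Cl2, −78 → −30 °C; Et3N; then Ph3P=CHCHO, CH2Cl2, 23 °C
Reagents that add atoms: (triphenylphosphoranylidene)acetaldehyde (O=CC=P(c1ccccc1)(c1ccccc1)c1ccccc1)
Why: Swern conditions oxidise the primary silyl ether directly to the aldehyde and leave the secondary one; Wittig reaction with the stabilised, non-basic ylide then gives the E-enal without epimerising the α-silyloxy aldehyde.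

Step 12
Reactants: 16 rac-2-bromo-4-[(2Z,5Z)-octa-2,5-dien-1-yl]-4-[(triethylsilyl)oxy]cyclopent-2-en-1-one; 22 methyl (4R,5E)-7-oxo-4-[(triethylsilyl)oxy]hept-5-enoate
Product: 24 methyl (4R,5E)-7-{3-bromo-5-[(2Z,5Z)-octa-2,5-dien-1-yl]-2-oxo-5-[(triethylsilyl)oxy]cyclopent-3-en-1-yl}-7-hydroxy-4-[(triethylsilyl)oxy]hept-5-enoate (diastereomer mixture), via lithium enolate 23 (not isolated)
Conditions: LiN(SiMe3)2, THF, −78 °C; then 22, −78 °C; aq. NH4Cl
Reagents that add atoms: none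
Why: Kinetic deprotonation at the only enolisable position (C8) and aldol 1,2-addition to the enal form the C7–C8 bond; the new C7 and C8 centres are uncontrolled and are removed in step 13.

Step 13
Reactants: 24 aldol adduct (diastereomer mixture)
Product: 26 methyl (4R,5E,7Z)-7-{(5R)-3-bromo-5-[(2Z,5Z)-octa-2,5-dien-1-yl]-2-oxo-5-[(triethylsilyl)oxy]cyclopent-3-en-1-ylidene}-4-[(triethylsilyl)oxy]hept-5-enoate, via mesylate 25 (not isolated)
Conditions: MsCl, Et3N (excess), CH2Cl2, −20 → 23 °C, dark; SiO2 chromatography, then HPLC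
Reagents that add atoms: none
Why: Mesylation and E1cB elimination give the cross-conjugated dienone as 7Z and 7E isomers; because C4 is fixed as R the two C12 series are diastereomers, and chromatography isolates the (7Z,12R) isomer 26.

Step 14
Reactants: 26 bis(triethylsilyl) ether of the target
Product: 27 methyl (4R,5E,7Z)-7-{(5R)-3-bromo-5-hydroxy-5-[(2Z,5Z)-octa-2,5-dien-1-yl]-2-oxocyclopent-3-en-1-ylidene}-4-hydroxyhept-5-enoate (CNP0168693.2)
Conditions: HF·pyridine, pyridine, THF, 0 °C, dark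
Reagents that add atoms: none
Why: Buffered fluoride desilylation frees both hydroxyls without base (no conjugate addition to the bromodienone), at low temperature (no lactonisation of the γ-hydroxy ester) and without touching a stereocentre or double bond.

## Compound list

1 | 1-bromopent-2-yne | CCC#CCBr | starting material
2 | prop-2-yn-1-ol | OCC#C | starting material
3 | octa-2,5-diyn-1-ol | CCC#CCC#CCO | intermediate
4 | (2Z,5Z)-octa-2,5-dien-1-ol | CC/C=C\C/C=C\CO | intermediate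
5 | (2Z,5Z)-1-bromoocta-2,5-diene | CC/C=C\C/C=C\CBr | intermediate
6 | furan-2-ylmethanol | OCc1ccco1 | starting material
7 | 2-(furan-2-ylmethoxy)tetrahydro-2H-pyran (racemic acetal) | C(OC1CCCCO1)c1ccco1 | intermediate
8 | 2-[(5-lithiofuran-2-yl)methoxy]tetrahydro-2H-pyran | [Li]c1ccc(COC2CCCCO2)o1 | intermediate
9 | 2-({5-[(2Z,5Z)-octa-2,5-dien-1-yl]furan-2-yl}methoxy)tetrahydro-2H-pyran | CC/C=C\C/C=C\Cc1ccc(COC2CCCCO2)o1 | intermediate
10 | {5-[(2Z,5Z)-octa-2,5-dien-1-yl]furan-2-yl}methanol | CC/C=C\C/C=C\Cc1ccc(CO)o1 | intermediate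
11 | rac-4-hydroxy-4-[(2Z,5Z)-octa-2,5-dien-1-yl]cyclopent-2-en-1-one | CC/C=C\C/C=C\CC1(O)C=CC(=O)C1 | intermediate
12 | 4-hydroxy-4-[(2Z,5Z)-octa-2,5-dien-1-yl]-6-oxabicyclo[3.1.0]hexan-2-one (racemic) | CC/C=C\C/C=C\CC1(O)CC(=O)C2OC21 | intermediate
13 | 2-bromo-3,4-dihydroxy-4-[(2Z,5Z)-octa-2,5-dien-1-yl]cyclopentan-1-one | CC/C=C\C/C=C\CC1(O)CC(=O)C(Br)C1O | intermediate
14 | 2-bromo-5-hydroxy-5-[(2Z,5Z)-octa-2,5-dien-1-yl]-3-oxocyclopentyl methanesulfonate | CC/C=C\C/C=C\CC1(O)CC(=O)C(Br)C1OS(C)(=O)=O | intermediate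
15 | rac-2-bromo-4-hydroxy-4-[(2Z,5Z)-octa-2,5-dien-1-yl]cyclopent-2-en-1-one | CC/C=C\C/C=C\CC1(O)C=C(Br)C(=O)C1 | intermediate
16 | rac-2-bromo-4-[(2Z,5Z)-octa-2,5-dien-1-yl]-4-[(triethylsilyl)oxy]cyclopent-2-en-1-one | CC/C=C\C/C=C\CC1(O[Si](CC)(CC)CC)C=C(Br)C(=O)C1 | intermediate
17 | (R)-5-(hydroxymethyl)dihydrofuran-2(3H)-one | OC[C@H]1CCC(=O)O1 | starting material
18 | potassium (R)-4,5-dihydroxypentanoate | [K+].[O-]C(=O)CC[C@@H](O)CO | intermediate
19 | methyl (R)-4,5-dihydroxypentanoate | COC(=O)CC[C@@H](O)CO | intermediate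
20 | methyl (R)-4,5-bis[(triethylsilyl)oxy]pentanoate | COC(=O)CC[C@@H](O[Si](CC)(CC)CC)CO[Si](CC)(CC)CC | intermediate
21 | methyl (R)-5-oxo-4-[(triethylsilyl)oxy]pentanoate | COC(=O)CC[C@@H](O[Si](CC)(CC)CC)C=O | intermediate
22 | methyl (4R,5E)-7-oxo-4-[(triethylsilyl)oxy]hept-5-enoate | COC(=O)CC[C@@H](O[Si](CC)(CC)CC)/C=C/C=O | intermediate
23 | lithium 5-bromo-3-[(2Z,5Z)-octa-2,5-dien-1-yl]-3-[(triethylsilyl)oxy]cyclopenta-1,4-dien-1-olate | CC/C=C\C/C=C\CC1(O[Si](CC)(CC)CC)C=C(Br)C(O[Li])=C1 | intermediate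
24 | methyl (4R,5E)-7-{3-bromo-5-[(2Z,5Z)-octa-2,5-dien-1-yl]-2-oxo-5-[(triethylsilyl)oxy]cyclopent-3-en-1-yl}-7-hydroxy-4-[(triethylsilyl)oxy]hept-5-enoate (mixture at C7, C8, C12) | CC/C=C\C/C=C\CC1(O[Si](CC)(CC)CC)C=C(Br)C(=O)C1C(O)/C=C/[C@H](O[Si](CC)(CC)CC)CCC(=O)OC | intermediate
25 | 7-methanesulfonate of 24 | CC/C=C\C/C=C\CC1(O[Si](CC)(CC)CC)C=C(Br)C(=O)C1C(OS(C)(=O)=O)/C=C/[C@H](O[Si](CC)(CC)CC)CCC(=O)OC | intermediate
26 | methyl (4R,5E,7Z)-7-{(5R)-3-bromo-5-[(2Z,5Z)-octa-2,5-dien-1-yl]-2-oxo-5-[(triethylsilyl)oxy]cyclopent-3-en-1-ylidene}-4-[(triethylsilyl)oxy]hept-5-enoate | CC/C=C\C/C=C\C[C@@]1(O[Si](CC)(CC)CC)C=C(Br)C(=O)/C1=C\C=C\[C@H](O[Si](CC)(CC)CC)CCC(=O)OC | intermediate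
27 | methyl (4R,5E,7Z)-7-{(5R)-3-bromo-5-hydroxy-5-[(2Z,5Z)-octa-2,5-dien-1-yl]-2-oxocyclopent-3-en-1-ylidene}-4-hydroxyhept-5-enoate | CC/C=C\C/C=C\C[C@@]1(O)C=C(Br)C(=O)/C1=C\C=C\[C@H](O)CCC(=O)OC | target

## Step count and risks

Total step count: 14. Longest linear sequence: 11 steps (steps 1, 2, 3, 5, 6, 7, 8, 9, 12, 13, 14).

Steps most likely to fail:

Step 6. A primary, 5-alkylated furfuryl alcohol ionises slowly and can oligomerise, and the step gives 11 only as a racemate. The fallback sets out from 4 and comes back at 11. Alcohol 4 is converted (N-chlorosuccinimide, Me2S, CH2Cl2, −20 °C) into (2Z,5Z)-1-chloroocta-2,5-diene F1. With active barium (BaI2 reduced by lithium biphenylide, THF, −78 °C) F1 gives chloro[(2Z,5Z)-octa-2,5-dien-1-yl]barium F2. F2 adds through its α-carbon, both Z double bonds intact, to the carbonyl of commercial (R)-4-[(tert-butyldimethylsilyl)oxy]cyclopent-2-en-1-one, anti to the silyloxy group, to give (1S,4R)-4-[(tert-butyldimethylsilyl)oxy]-1-[(2Z,5Z)-octa-2,5-dien-1-yl]cyclopent-2-en-1-ol F3. Bu4NF gives (1S,4R)-1-[(2Z,5Z)-octa-2,5-dien-1-yl]cyclopent-2-ene-1,4-diol F4, and MnO2 in CH2Cl2 oxidises only the secondary allylic alcohol to (4S)-4-hydroxy-4-[(2Z,5Z)-octa-2,5-dien-1-yl]cyclopent-2-en-1-one F5. F5 is the (S)-enantiomer of 11 and takes its place from step 7 on. C12 is then fixed by the purchased silyloxy stereocentre and the epimer separation in step 13 falls away.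

Step 8. The acid-sensitive epoxy alcohol may lose the tertiary hydroxyl or open the wrong way. The fallback sets out from 5 and comes back at 15. Commercial 3-bromofuran-2-carbaldehyde is reduced (NaBH4, MeOH) to (3-bromofuran-2-yl)methanol F6 and protected (3,4-dihydro-2H-pyran, PPTS) as 2-[(3-bromofuran-2-yl)methoxy]tetrahydro-2H-pyran F7. LiN(i-Pr)2 (THF, −78 °C) removes the C5 proton without bromine–lithium exchange to give 2-[(3-bromo-5-lithiofuran-2-yl)methoxy]tetrahydro-2H-pyran F8. F8 is alkylated by 5 to 2-({3-bromo-5-[(2Z,5Z)-octa-2,5-dien-1-yl]furan-2-yl}methoxy)tetrahydro-2H-pyran F9. Under the aqueous ZnCl2 conditions of step 6 the liberated {3-bromo-5-[(2Z,5Z)-octa-2,5-dien-1-yl]furan-2-yl}methanol F10 rearranges directly to 15. The bromine then arrives with the furan and no epoxide is made.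

Step 13. The elimination is not stereospecific and may favour the 7E isomer. The fallback sets out from 24 and comes back at 26. The elimination is run as in step 13 and the (7E,12R) isomer, methyl (4R,5E,7E)-7-{(5R)-3-bromo-5-[(2Z,5Z)-octa-2,5-dien-1-yl]-2-oxo-5-[(triethylsilyl)oxy]cyclopent-3-en-1-ylidene}-4-[(triethylsilyl)oxy]hept-5-enoate F11, is collected instead of discarded. F11 is irradiated (350 nm, benzene, 10 °C) to a photostationary 7E/7Z mixture, 26 is separated by HPLC and F11 is recycled. The 7Z geometry is then set by photoisomerisation, not by the elimination.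

## Further compounds

F1 | step 6 | (2Z,5Z)-1-chloroocta-2,5-diene | CC/C=C\C/C=C\CCl
F2 | step 6 | chloro[(2Z,5Z)-octa-2,5-dien-1-yl]barium | CC/C=C\C/C=C\C[Ba]Cl
F3 | step 6 | (1S,4R)-4-[(tert-butyldimethylsilyl)oxy]-1-[(2Z,5Z)-octa-2,5-dien-1-yl]cyclopent-2-en-1-ol | CC/C=C\C/C=C\C[C@@]1(O)C=C[C@H](O[Si](C)(C)C(C)(C)C)C1
F4 | step 6 | (1S,4R)-1-[(2Z,5Z)-octa-2,5-dien-1-yl]cyclopent-2-ene-1,4-diol | CC/C=C\C/C=C\C[C@@]1(O)C=C[C@H](O)C1
F5 | step 6 | (4S)-4-hydroxy-4-[(2Z,5Z)-octa-2,5-dien-1-yl]cyclopent-2-en-1-one | CC/C=C\C/C=C\C[C@@]1(O)C=CC(=O)C1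
F6 | step 8 | (3-bromofuran-2-yl)methanol | OCc1occc1Br
F7 | step 8 | 2-[(3-bromofuran-2-yl)methoxy]tetrahydro-2H-pyran | Brc1ccoc1COC1CCCCO1
F8 | step 8 | 2-[(3-bromo-5-lithiofuran-2-yl)methoxy]tetrahydro-2H-pyran | [Li]c1cc(Br)c(COC2CCCCO2)o1
F9 | step 8 | 2-({3-bromo-5-[(2Z,5Z)-octa-2,5-dien-1-yl]furan-2-yl}methoxy)tetrahydro-2H-pyran | CC/C=C\C/C=C\Cc1cc(Br)c(COC2CCCCO2)o1
F10 | step 8 | {3-bromo-5-[(2Z,5Z)-octa-2,5-dien-1-yl]furan-2-yl}methanol | CC/C=C\C/C=C\Cc1cc(Br)c(CO)o1
F11 | step 13 | methyl (4R,5E,7E)-7-{(5R)-3-bromo-5-[(2Z,5Z)-octa-2,5-dien-1-yl]-2-oxo-5-[(triethylsilyl)oxy]cyclopent-3-en-1-ylidene}-4-[(triethylsilyl)oxy]hept-5-enoate | CC/C=C\C/C=C\C[C@@]1(O[Si](CC)(CC)CC)C=C(Br)C(=O)/C1=C/C=C/[C@H](O[Si](CC)(CC)CC)CCC(=O)OC
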